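Remark: all positions are given in the indane numbering of the target (C1–C3 cyclopentane with the gem-dimethyl carbon C2, fusion carbons C3a and C7a, C4 acetoxymethyl, C5 chloroethyl, C6 butanoyloxymethyl, C7–H), also for monocyclic, pyran and pyrylium intermediates.

## Structural features

The target is a 2,2-dimethylindane: a cyclopentane (C1, C2 with the gem-dimethyl group, C3) fused through C3a–C7a to a benzene ring that keeps a single hydrogen, at C7. The other three benzene carbons carry a contiguous array of arms: acetoxymethyl on C4, 2-chloroethyl on C5 and butanoyloxymethyl on C6, so C5 is flanked on both sides and C4 also abuts the fusion carbon C3a. There is no stereocentre; every problem is one of regiochemistry and of telling similar groups apart. The fragile groups are the two different benzylic esters (transesterification, acyl scrambling, hydrogenolysis) and the primary chloride, which would alkylate a free benzylic hydroxyl on C4 or C6 to an isochroman and would eliminate under strong base. The chloride therefore has to come last and the two acyl groups have to be introduced one after the other. The real difficulty is to place five different substituents on one benzene ring without isomers and to distinguish the oxygens on C4 and C6, which differ only in having two or one ortho neighbours. The feature exploited is that C5 with its arm is one carbon lying between two carbons that can be ester-bearing α-carbons of a pyrylium ring: the chain C4–C3a–C7a–C7–C6 is held in a cyclopenta[c]pyrylium cation (its C1 = C4, C3 = C6, C4 = C7, C4a = C7a, C7a = C3a) with oxygen in the place of C5, and an alkylidenephosphorane delivers C5 while the oxygen leaves as Ph3PO. With this mapping cation, ylide and arene agree atom for atom, so no structural correction is needed.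

## Logic of the disconnections

**22 ⇒ 21.** The C–Cl bond of the arm is cut. The chloride is made last because a chloroethyl group beside a free benzylic hydroxyl would close to an isochroman, and because hydride and strong base would attack it. The gain is that every earlier step handles a protected alcohol. The forward step must substitute a primary alcohol under neutral conditions beside two benzylic esters.

**21 ⇒ 20.** The O–Si bond is restored. A silyl ether is orthogonal to both esters and to hydride. The forward step must remove it without generating an alkoxide that could shuffle acyl groups.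

**20 ⇒ 19 ⇒ 18.** The two acyl C–O bonds are cut, acetate first and butanoate second, so that in the forward sense the less hindered C6 hydroxyl is acylated selectively and the remaining one needs no selectivity. The gain is a diol with two equal functional groups. The demand is discrimination between a benzylic hydroxyl with one ortho neighbour and one with two.

**18 ⇒ 17.** Both carbinol carbons are taken back to the ester level. Esters are what the ring synthesis needs at C4 and C6, and one reduction sets both. The forward step must spare the silyl ether.

**17 ⇒ 13 + 16.** C4–C5 and C5–C6 are cut, and C5 with its arm is replaced by the oxygen of 13. The most crowded carbon is thus installed last, and the positions of the other substituents are already fixed in 13. The forward step requires the ylide to add at an α-carbon of 13 rather than remove a proton from C1–H2 or add at C7a.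

- Both α-carbons of 13 keep ester groups, not CH2OR groups, so that there is no acidic α-CH2.
- Attack at either α-carbon leads to 17.
- As an improvement in the reagents, 16 is used in barely more than one equivalent, and the second proton is removed by an amidine instead of a second equivalent of ylide.

**16 ⇒ 15 ⇒ 14.** The P=C bond comes from a P–C bond and a C–H bond, and the P–C bond from a primary bromide. This only requires a base that leaves the silyl ether intact.

**13 ⇒ 12 ⇒ 11.** The ring C–O bond is opened and the C7a–H restored. A 1,5-diketone is the standard pyrylium precursor, and in 11 neither ketone has an outer α-carbon, so no aldol ring closure can interfere. The demand is hydride removal from an electron-poor 4H-pyran.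

**11 ⇒ 10 ⇒ 7 + 9.** The C7–C7a bond is cut as a Michael addition. This gives an enone that holds C4, C3a, C7a and the cyclopentane, and a two-carbon donor that holds C6 and C7. The forward step must favour conjugate addition over addition to the very electrophilic C4 carbonyl.

**9 ⇒ 8.** The O–Si bond is cut; only the methyl group of 8 can enolise.

**7 ⇒ 6 + 5, then 6 ⇒ 4 ⇒ 3 ⇒ 2 ⇒ 1.** The C3a–C4 bond is cut to an alkenyl anion and an oxalate. The C–Li, C–Sn and C–O bonds lead back to the enolate of 1. The whole regiochemistry of the cyclopentane is decided when 1 is enolised, which must occur on the side remote from the quaternary carbon.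

## Other disconnections considered

**Alternative 1:** pyranone–alkyne cycloaddition.
- Cut: C4–C5 and C6–C7 of the benzene ring, with the C4 carboxyl and the C5 arm tied together as a lactone.
- Forward key step: heating the pyranone ester A2 at high dilution would let the pyranone diene add across the tethered alkyne; decarboxylative cycloreversion of the bridged adduct would give the cyclopenta-fused dihydroisocoumarin A1.
- In favour: intramolecular pyranone–alkyne cycloaddition with decarboxylation is an established arene synthesis, and the tether fixes the regiochemistry.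
- In favour: C4 arrives as a lactone carbonyl and C6 as a silyl ether. On this point the alternative is better than the chosen plan, which has to separate the two carbinols by steric discrimination. On mechanistic security it is also better, since no new reaction type is needed.
- Against: an ester tether prefers the conformer that holds diene and alkyne apart, so high temperature and dilution would be needed.
- Against: reductive opening of the lactone of A1 frees the C4 carbinol and the arm hydroxyl together. These two are set up to close to an isochroman as soon as either is activated, so extra protection steps would precede chlorination.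
- Against: A2 needs a fused pyranone acid that itself takes several steps.
- Step economy: about equal to the chosen plan, or somewhat longer. The chosen plan is more convergent, because ring carbon and arm arrive in one reagent.

**Alternative 2:** hexadehydro-Diels–Alder cascade.
- Cut: C3a–C7a and C6–C7 (both rings at once) together with C5–CH2 and C4–C(=O).
- Forward key step: heating triyne A4 with dimethyl malonate A6 and Cs2CO3 would give aryne A5, which would insert into a C–C bond of A6 to give A3.
- In favour: four skeletal bonds and two rings would form in one operation from an acyclic precursor. In bond economy and probably in step count this is better than the chosen plan.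
- In favour: C6 (silyl ether) is distinguished from C4 (ester), which is also better than the chosen plan.
- Against: the tether is an unactivated all-carbon chain and the diynophile a terminal alkyne, so a high temperature would be needed in the presence of base and of acidic propargylic and acetylenic hydrogens.
- Against: the direction of malonate addition to A5 depends on aryne distortion by the fused ring and by the C6 substituent and is not secured. In the chosen plan both modes of attack converge on one arene.
- Against: the two ester groups of A3 would be reduced together and lead to the same isochroman-prone pair of hydroxyls as in Alternative 1.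
- Mechanistic security: lower than for the chosen plan.

**Alternative 3:** dienol–benzene rearrangement.
- Cut: the C3–C3a bond, made by a 1,2-shift; the six-membered ring is present beforehand as a cyclohexadienol.
- Forward key step: catalytic p-toluenesulfonic acid would ionise the tertiary dienol A8; a cyclobutane CH2 would migrate from the spiro carbon to the neighbouring cationic carbon, and proton loss would give the vinyl indane A7.
- In favour: A8 is symmetrical, so either migration would give the same arene. Here the alternative is the equal of the chosen plan.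
- In favour: relief of four-ring strain and aromatisation drive the step, and catalytic acid at ambient temperature is milder than the conditions of the chosen key step. On conditions the alternative is better.
- Against: the two carbinols of A7 carry identical silyl ethers, so on the C4/C6 problem it is only equal to the chosen plan.
- Against: the vinyl group would still need anti-Markovnikov conversion into the chloroethyl arm.
- Against: the cation could be diverted by loss of a silyloxy group or by vinyl shift.
- Step economy: worse, because A8 would have to be assembled over many steps from a 3,3-dimethylcyclobutane building block.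

Key step: step 8

## Route

Step 1
Reactants: 1 3,3-dimethylcyclopentan-1-one
Product: 3 4,4-dimethylcyclopent-1-en-1-yl trifluoromethanesulfonate, via lithium enolate 2 (not isolated)
Conditions: LiN(i-Pr)2 (1.05 equiv), THF, −78 °C; then PhNTf2, −78 → 0 °C
Reagents that add atoms: N-phenylbis(trifluoromethanesulfonimide), O=S(=O)(N(c1ccccc1)S(=O)(=O)C(F)(F)F)C(F)(F)F
Why: Kinetic enolisation followed by O-triflation; the amide base should take a proton from the methylene remote from the quaternary carbon, because the other α-methylene is shielded by the gem-dimethyl group, and this fixes the double bond position.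

Step 2
Reactants: 3 4,4-dimethylcyclopent-1-en-1-yl trifluoromethanesulfonate
Product: 4 (4,4-dimethylcyclopent-1-en-1-yl)trimethylstannane
Conditions: Me3SnSnMe3, Pd(PPh3)4 (5 mol %), LiCl, THF, 65 °C
Reagents that add atoms: hexamethyldistannane, C[Sn](C)(C)[Sn](C)(C)C
Why: Palladium-catalysed stannylation of an enol triflate (Stille-type coupling with a distannane); the alkene position is retained.

Step 3
Reactants: 4 (4,4-dimethylcyclopent-1-en-1-yl)trimethylstannane; 5 diethyl oxalate
Product: 7 ethyl 2-(4,4-dimethylcyclopent-1-en-1-yl)-2-oxoacetate, via vinyllithium 6 (not isolated)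
Conditions: MeLi, THF, −78 °C; cannulated into (CO2Et)2 (3 equiv), THF, −78 °C; AcOH quench at −78 °C
Reagents that add atoms: none
Why: Tin–lithium exchange, then monoacylation of the alkenyllithium by an oxalate diester; inverse addition into excess oxalate at low temperature keeps the tetrahedral adduct intact until the quench and prevents a second addition.

Step 4
Reactants: 8 ethyl pyruvate
Product: 9 ethyl 2-[(trimethylsilyl)oxy]prop-2-enoate
Conditions: Me3SiCl, Et3N, DMF, 25 → 40 °C; pentane extraction, distillation
Reagents that add atoms: chlorotrimethylsilane, C[Si](C)(C)Cl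
Why: O-silylation under soft enolisation; only the methyl group can enolise, so a single silyl enol ether is possible.

Step 5
Reactants: 7 ethyl 2-(4,4-dimethylcyclopent-1-en-1-yl)-2-oxoacetate; 9 ethyl 2-[(trimethylsilyl)oxy]prop-2-enoate
Product: 11 ethyl 3-[2-(2-ethoxy-2-oxoacetyl)-4,4-dimethylcyclopentyl]-2-oxopropanoate (racemic diastereomer mixture), via silyl enol ether adduct 10 (not isolated)
Conditions: Cu(OTf)2 (10 mol %), CH2Cl2, −78 → 0 °C; then 1 M HCl, THF, 25 °C
Reagents that add atoms: none
Why: Mukaiyama–Michael addition; two-point binding of the 1,2-dicarbonyl unit to the copper salt activates the β-carbon (C7a), and the silyl group passes to the new enolate, which is hydrolysed on work-up. The two new stereocentres (C3a, C7a) are left uncontrolled because both become sp2 in step 6.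

Step 6
Reactants: 11 ethyl 3-[2-(2-ethoxy-2-oxoacetyl)-4,4-dimethylcyclopentyl]-2-oxopropanoate
Product: 13 1,3-bis(ethoxycarbonyl)-6,6-dimethyl-6,7-dihydro-5H-cyclopenta[c]pyrylium tetrafluoroborate, via 4H-pyran 12 (not isolated)
Conditions: Ph3CBF4 (1.2 equiv), AcOH/Ac2O, 60–80 °C; precipitation with dry Et2O
Reagents that add atoms: triphenylcarbenium tetrafluoroborate, [C+](c1ccccc1)(c1ccccc1)c1ccccc1.F[B-](F)(F)F
Why: Cyclodehydration of the 1,5-diketone to the 4H-pyran and hydride abstraction from its doubly allylic C7a–H by the trityl cation, the standard pyrylium synthesis from 1,5-diketones; Ac2O takes up the water.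

Step 7
Reactants: 14 (3-bromopropoxy)(tert-butyl)dimethylsilane
Product: 15 {3-[(tert-butyldimethylsilyl)oxy]propyl}triphenylphosphonium bromide
Conditions: PPh3, MeCN, 80 °C
Reagents that add atoms: triphenylphosphine, c1ccc(cc1)P(c1ccccc1)c1ccccc1
Why: SN2 quaternisation of the phosphine by a primary bromide; the silyl ether survives the neutral conditions.

Step 8
Reactants: 13 1,3-bis(ethoxycarbonyl)-6,6-dimethyl-6,7-dihydro-5H-cyclopenta[c]pyrylium tetrafluoroborate; 15 {3-[(tert-butyldimethylsilyl)oxy]propyl}triphenylphosphonium bromide
Product: 17 diethyl 5-{2-[(tert-butyldimethylsilyl)oxy]ethyl}-2,2-dimethyl-2,3-dihydro-1H-indene-4,6-dicarboxylate, via phosphorus ylide 16 (not isolated)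
Conditions: 15 (1.1 equiv), NaN(SiMe3)2 (1.05 equiv), THF, −78 → 0 °C; ylide solution added slowly to 13 in THF/CH2Cl2, −78 °C; then DBU (1.5 equiv), −78 → 25 °C, finally 50 °C
Reagents that add atoms: none
Why: Proposed new method: the ylide carbon should add to an α-carbon of the pyrylium ring (most probably C6, whose neighbour C7 carries only hydrogen) to give a 2H-pyran, which opens electrocyclically to a dienyl α-keto ester bearing the phosphonium group. DBU then removes the P–CH proton, now vinylogously activated, and the new ylide attacks the C4 keto group in a six-membered intramolecular Wittig closure (formally 6-exo-trig addition, then collapse of the oxaphosphetane), so that C5–C6 and C4–C5 are formed and the ring oxygen leaves as Ph3PO. The closest known reaction type is the conversion of 2,4,6-triarylpyrylium salts into benzenes with alkylidenetriphenylphosphoranes; a pyrylium with two α-ester groups and a fused alkyl ring has not been used in it. Attack at C4 instead of C6 gives the same arene by the mirror sequence, so no α/α' selectivity is needed, and no stereocentre is formed. What is needed is α-addition in preference to deprotonation of the γ-CH2 (C1), to γ-addition and to electron transfer. Both α-carbons carry esters (no α-C–H, highest positive charge) and the γ-carbon is fully substituted; the ylide meets an excess of cation at −78 °C and is never present together with a second strong base. The ester on the ring-opened ketone makes it a strong Wittig acceptor, and aromatisation makes the closure irreversible. The C6=C7 geometry of the open form need not be controlled, because the pyran/dienone equilibrium and the delocalised ylide allow rotation.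

Step 9
Reactants: 17 diethyl 5-{2-[(tert-butyldimethylsilyl)oxy]ethyl}-2,2-dimethyl-2,3-dihydro-1H-indene-4,6-dicarboxylate
Product: 18 (5-{2-[(tert-butyldimethylsilyl)oxy]ethyl}-2,2-dimethyl-2,3-dihydro-1H-indene-4,6-diyl)dimethanol
Conditions: LiAlH4 (2.5 equiv), THF, 0 → 25 °C; aqueous NaOH work-up
Reagents that add atoms: none
Why: Hydride reduction of both aryl esters to benzylic alcohols; a primary silyl ether is stable to LiAlH4 at or below room temperature.

Step 10
Reactants: 18 (5-{2-[(tert-butyldimethylsilyl)oxy]ethyl}-2,2-dimethyl-2,3-dihydro-1H-indene-4,6-diyl)dimethanol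
Product: 19 (5-{2-[(tert-butyldimethylsilyl)oxy]ethyl}-4-(hydroxymethyl)-2,2-dimethylindan-6-yl)methyl butanoate
Conditions: vinyl butanoate (3 equiv), immobilised Candida antarctica lipase B, t-BuOMe, 30 °C, stopped at full consumption of 18
Reagents that add atoms: vinyl butanoate, CCCC(=O)OC=C
Why: Lipase-catalysed irreversible transesterification with an enol ester; the C6 carbinol has one ortho neighbour and the C4 carbinol two (the C5 arm and the C3 methylene), so the enzyme should acylate C6 first.

Step 11
Reactants: 19 (5-{2-[(tert-butyldimethylsilyl)oxy]ethyl}-4-(hydroxymethyl)-2,2-dimethylindan-6-yl)methyl butanoate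
Product: 20 [4-(acetoxymethyl)-5-{2-[(tert-butyldimethylsilyl)oxy]ethyl}-2,2-dimethylindan-6-yl]methyl butanoate
Conditions: Ac2O, pyridine, DMAP (cat.), CH2Cl2, 0 → 25 °C
Reagents that add atoms: acetic anhydride, CC(=O)OC(C)=O
Why: DMAP-catalysed acetylation of the remaining hindered primary benzylic alcohol; butanoate and silyl ether are inert.

Step 12
Reactants: 20 [4-(acetoxymethyl)-5-{2-[(tert-butyldimethylsilyl)oxy]ethyl}-2,2-dimethylindan-6-yl]methyl butanoate
Product: 21 [4-(acetoxymethyl)-5-(2-hydroxyethyl)-2,2-dimethylindan-6-yl]methyl butanoate
Conditions: HF·pyridine, pyridine/THF, 0 → 25 °C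
Reagents that add atoms: none
Why: Fluoride cleavage of the primary silyl ether under buffered, weakly acidic conditions, which avoid the alkoxide-induced acyl transfer that a basic fluoride source could cause.

Step 13
Reactants: 21 [4-(acetoxymethyl)-5-(2-hydroxyethyl)-2,2-dimethylindan-6-yl]methyl butanoate
Product: 22 [4-(acetoxymethyl)-5-(2-chloroethyl)-2,2-dimethylindan-6-yl]methyl butanoate (CNP0321917.0)
Conditions: PPh3, N-chlorosuccinimide, CH2Cl2, 0 → 25 °C
Reagents that add atoms: N-chlorosuccinimide, O=C1CCC(=O)N1Cl
Why: Appel-type chlorination: the alcohol is activated as an alkoxyphosphonium ion and displaced by chloride in an SN2 step under neutral conditions; with both benzylic oxygens acylated no isochroman can form.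

## Compound list

1 | 3,3-dimethylcyclopentan-1-one | CC1(C)CCC(=O)C1 | starting material
2 | lithium 4,4-dimethylcyclopent-1-en-1-olate | [Li+].[O-]C1=CCC(C)(C)C1 | intermediate (not isolated)
3 | 4,4-dimethylcyclopent-1-en-1-yl trifluoromethanesulfonate | CC1(C)CC=C(OS(=O)(=O)C(F)(F)F)C1 | intermediate
4 | (4,4-dimethylcyclopent-1-en-1-yl)trimethylstannane | CC1(C)CC=C([Sn](C)(C)C)C1 | intermediate
5 | diethyl oxalate | CCOC(=O)C(=O)OCC | starting material
6 | (4,4-dimethylcyclopent-1-en-1-yl)lithium | [Li]C1=CCC(C)(C)C1 | intermediate (not isolated)
7 | ethyl 2-(4,4-dimethylcyclopent-1-en-1-yl)-2-oxoacetate | CCOC(=O)C(=O)C1=CCC(C)(C)C1 | intermediate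
8 | ethyl pyruvate | CCOC(=O)C(C)=O | starting material
9 | ethyl 2-[(trimethylsilyl)oxy]prop-2-enoate | CCOC(=O)C(=C)O[Si](C)(C)C | intermediate
10 | ethyl 3-{2-[2-ethoxy-2-oxo-1-(trimethylsilyloxy)ethylidene]-4,4-dimethylcyclopentyl}-2-oxopropanoate (racemic, alkene geometry not defined) | CCOC(=O)C(=O)CC1CC(C)(C)CC1=C(O[Si](C)(C)C)C(=O)OCC | intermediate (not isolated)
11 | ethyl 3-[2-(2-ethoxy-2-oxoacetyl)-4,4-dimethylcyclopentyl]-2-oxopropanoate (racemic, cis/trans mixture) | CCOC(=O)C(=O)CC1CC(C)(C)CC1C(=O)C(=O)OCC | intermediate
12 | diethyl 6,6-dimethyl-4a,5,6,7-tetrahydrocyclopenta[c]pyran-1,3-dicarboxylate (racemic) | CCOC(=O)C1=CC2CC(C)(C)CC2=C(C(=O)OCC)O1 | intermediate (not isolated)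
13 | 1,3-bis(ethoxycarbonyl)-6,6-dimethyl-6,7-dihydro-5H-cyclopenta[c]pyrylium tetrafluoroborate | CCOC(=O)c1cc2c(c(C(=O)OCC)[o+]1)CC(C)(C)C2.F[B-](F)(F)F | intermediate
14 | (3-bromopropoxy)(tert-butyl)dimethylsilane | BrCCCO[Si](C)(C)C(C)(C)C | starting material
15 | {3-[(tert-butyldimethylsilyl)oxy]propyl}triphenylphosphonium bromide | CC(C)(C)[Si](C)(C)OCCC[P+](c1ccccc1)(c1ccccc1)c1ccccc1.[Br-] | intermediate
16 | {3-[(tert-butyldimethylsilyl)oxy]propylidene}triphenylphosphorane | CC(C)(C)[Si](C)(C)OCCC=P(c1ccccc1)(c1ccccc1)c1ccccc1 | intermediate (not isolated)
17 | diethyl 5-{2-[(tert-butyldimethylsilyl)oxy]ethyl}-2,2-dimethyl-2,3-dihydro-1H-indene-4,6-dicarboxylate | CCOC(=O)c1cc2c(c(C(=O)OCC)c1CCO[Si](C)(C)C(C)(C)C)CC(C)(C)C2 | intermediate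
18 | (5-{2-[(tert-butyldimethylsilyl)oxy]ethyl}-2,2-dimethyl-2,3-dihydro-1H-indene-4,6-diyl)dimethanol | OCc1cc2c(c(CO)c1CCO[Si](C)(C)C(C)(C)C)CC(C)(C)C2 | intermediate
19 | (5-{2-[(tert-butyldimethylsilyl)oxy]ethyl}-4-(hydroxymethyl)-2,2-dimethylindan-6-yl)methyl butanoate | CCCC(=O)OCc1cc2c(c(CO)c1CCO[Si](C)(C)C(C)(C)C)CC(C)(C)C2 | intermediate
20 | [4-(acetoxymethyl)-5-{2-[(tert-butyldimethylsilyl)oxy]ethyl}-2,2-dimethylindan-6-yl]methyl butanoate | CCCC(=O)OCc1cc2c(c(COC(C)=O)c1CCO[Si](C)(C)C(C)(C)C)CC(C)(C)C2 | intermediate
21 | [4-(acetoxymethyl)-5-(2-hydroxyethyl)-2,2-dimethylindan-6-yl]methyl butanoate | CCCC(=O)OCc1cc2c(c(COC(C)=O)c1CCO)CC(C)(C)C2 | intermediate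
22 | [4-(acetoxymethyl)-5-(2-chloroethyl)-2,2-dimethylindan-6-yl]methyl butanoate | CCCC(=O)OCc1cc2c(c(COC(C)=O)c1CCCl)CC(C)(C)C2 | target

## Step count and risk

Total step count: 13 (steps 4 and 7 prepare the two side components).
Longest linear sequence: 11 steps (steps 1, 2, 3, 5, 6, 8, 9, 10, 11, 12, 13, from 1 to 22).

Least certain steps:

**Step 8 (key step).**
- What may go wrong: proton abstraction from the γ-CH2 (C1) of 13 by the strongly basic ylide, giving a methylenepyran; electron transfer from the ylide to the very electron-poor cation; or addition at the γ-carbon, which gives a 4H-pyran that cannot continue.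
- Why: all three are open to a pyrylium ion that is both alkyl-substituted and strongly activated.
- Fallback (known chemistry, no pyrylium), from 1 back to 17:
  - Formylation of 1 (HCO2Et, NaOEt) on the unhindered α-carbon gives 2-(hydroxymethylidene)-4,4-dimethylcyclopentan-1-one F1.
  - Base-mediated [3+3] condensation of F1 with diethyl 3-oxopentanedioate (NaOEt, EtOH), the classical phenol-forming annulation of hydroxymethylene ketones, gives diethyl 5-hydroxy-2,2-dimethylindane-4,6-dicarboxylate F2, in which the phenol carbon is C5.
  - Tf2O/pyridine gives diethyl 2,2-dimethyl-5-{[(trifluoromethyl)sulfonyl]oxy}indane-4,6-dicarboxylate F3.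
  - Stille coupling with tributyl(vinyl)stannane (Pd(PPh3)4, LiCl, dioxane, 100 °C) gives diethyl 5-ethenyl-2,2-dimethylindane-4,6-dicarboxylate F4.
  - 9-BBN, then NaBO3·4H2O, gives diethyl 5-(2-hydroxyethyl)-2,2-dimethylindane-4,6-dicarboxylate F5, which is silylated at once (TBSCl, imidazole) to forestall lactonisation and returns to the route at 17.

**Step 6.**
- What may go wrong: incomplete hydride transfer, and hydrolytic ring opening of the cation during isolation.
- Why: the two ester groups make 12 a poor hydride donor and 13 a strong electrophile.
- Fallback, from 11 back to 13: ring closure and oxidation are separated and the oxidation is given to a quinone instead of a carbocation. 11 is cyclodehydrated with catalytic p-toluenesulfonic acid in toluene with azeotropic removal of water, and 12 is isolated. 12 is then dehydrogenated with DDQ in MeCN in the presence of HBF4·OEt2 (protonated DDQ is the stronger hydride acceptor), and 13 is precipitated with ether. No new compound is involved.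

**Step 5.**
- What may go wrong: carbonyl addition at the C4 keto group in place of conjugate addition, or no turnover.
- Why: the donor is an electron-poor silyl enol ether and the acceptor carries substituents on both alkene carbons.
- Fallback, from 7 back to 11:
  - Base-catalysed Michael addition of the soft, stabilised donor diethyl 2-oxobutanedioate (sodium salt, EtOH/THF) gives diethyl 2-[2-(2-ethoxy-2-oxoacetyl)-4,4-dimethylcyclopentyl]-3-oxobutanedioate F6.
  - Hot aqueous HCl/AcOH hydrolyses the esters and decarboxylates the β-keto acid unit to 3-[2-(carboxycarbonyl)-4,4-dimethylcyclopentyl]-2-oxopropanoic acid F7.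
  - Fischer esterification (EtOH, H2SO4) returns to 11.

**Step 10.**
- What may go wrong: insufficient discrimination between the two primary benzylic hydroxyls, or slow enzymatic turnover, leading to regioisomeric monoesters and diester.
- Why: the two sites differ only by one ortho neighbour.
- Fallback, from 17 back to 20, replaces steric selection at the diol stage by chemoselective operations on the esters:
  - LiOH (THF/MeOH/H2O, 25 °C) saponifies only the C6 ester, since the doubly ortho-substituted C4 ester resists hydroxide, and gives 5-{2-[(tert-butyldimethylsilyl)oxy]ethyl}-4-(ethoxycarbonyl)-2,2-dimethylindane-6-carboxylic acid F8.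
  - LiEt3BH reduces the remaining ester while the carboxylate is inert, giving 5-{2-[(tert-butyldimethylsilyl)oxy]ethyl}-4-(hydroxymethyl)-2,2-dimethylindane-6-carboxylic acid F9.
  - Ac2O/pyridine gives 4-(acetoxymethyl)-5-{2-[(tert-butyldimethylsilyl)oxy]ethyl}-2,2-dimethylindane-6-carboxylic acid F10.
  - BH3·SMe2 reduces the acid in the presence of the acetate to [5-{2-[(tert-butyldimethylsilyl)oxy]ethyl}-6-(hydroxymethyl)-2,2-dimethylindan-4-yl]methyl acetate F11.
  - Butanoyl chloride/pyridine returns to 20.

**Step 1.**
- What may go wrong: incomplete regiocontrol in the enolisation. The isomeric enol triflate would be carried through to the 1,1-dimethylindane series and would be hard to remove.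
- Why: both α-carbons are methylenes and differ only in their distance from the quaternary carbon.
- Fallback, from 1 back to 3:
  - Dehydrogenation of 1 (IBX, DMSO, 70 °C) can occur only on the side that has a β-hydrogen and gives 4,4-dimethylcyclopent-2-en-1-one F12.
  - Dissolving-metal reduction (Li, liquid NH3/THF, one equivalent of t-BuOH, −78 °C) produces enolate 2 with the double bond fixed by the former enone.
  - After removal of NH3, PhNTf2 gives 3.

Further compounds
F1 | step 8 | 2-(hydroxymethylidene)-4,4-dimethylcyclopentan-1-one | O=C1CC(C)(C)CC1=CO
F2 | step 8 | diethyl 5-hydroxy-2,2-dimethylindane-4,6-dicarboxylate | CCOC(=O)c1cc2c(c(C(=O)OCC)c1O)CC(C)(C)C2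
F3 | step 8 | diethyl 2,2-dimethyl-5-{[(trifluoromethyl)sulfonyl]oxy}indane-4,6-dicarboxylate | CCOC(=O)c1cc2c(c(C(=O)OCC)c1OS(=O)(=O)C(F)(F)F)CC(C)(C)C2
F4 | step 8 | diethyl 5-ethenyl-2,2-dimethylindane-4,6-dicarboxylate | CCOC(=O)c1cc2c(c(C(=O)OCC)c1C=C)CC(C)(C)C2
F5 | step 8 | diethyl 5-(2-hydroxyethyl)-2,2-dimethylindane-4,6-dicarboxylate | CCOC(=O)c1cc2c(c(C(=O)OCC)c1CCO)CC(C)(C)C2
F0 | step 6 | none | none
F6 | step 5 | diethyl 2-[2-(2-ethoxy-2-oxoacetyl)-4,4-dimethylcyclopentyl]-3-oxobutanedioate (diastereomer mixture) | CCOC(=O)C(=O)C(C(=O)OCC)C1CC(C)(C)CC1C(=O)C(=O)OCC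
F7 | step 5 | 3-[2-(carboxycarbonyl)-4,4-dimethylcyclopentyl]-2-oxopropanoic acid (diastereomer mixture) | OC(=O)C(=O)CC1CC(C)(C)CC1C(=O)C(=O)O
F8 | step 10 | 5-{2-[(tert-butyldimethylsilyl)oxy]ethyl}-4-(ethoxycarbonyl)-2,2-dimethylindane-6-carboxylic acid | OC(=O)c1cc2c(c(C(=O)OCC)c1CCO[Si](C)(C)C(C)(C)C)CC(C)(C)C2
F9 | step 10 | 5-{2-[(tert-butyldimethylsilyl)oxy]ethyl}-4-(hydroxymethyl)-2,2-dimethylindane-6-carboxylic acid | OC(=O)c1cc2c(c(CO)c1CCO[Si](C)(C)C(C)(C)C)CC(C)(C)C2
F10 | step 10 | 4-(acetoxymethyl)-5-{2-[(tert-butyldimethylsilyl)oxy]ethyl}-2,2-dimethylindane-6-carboxylic acid | OC(=O)c1cc2c(c(COC(C)=O)c1CCO[Si](C)(C)C(C)(C)C)CC(C)(C)C2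
F11 | step 10 | [5-{2-[(tert-butyldimethylsilyl)oxy]ethyl}-6-(hydroxymethyl)-2,2-dimethylindan-4-yl]methyl acetate | OCc1cc2c(c(COC(C)=O)c1CCO[Si](C)(C)C(C)(C)C)CC(C)(C)C2
F12 | step 1 | 4,4-dimethylcyclopent-2-en-1-one | O=C1C=CC(C)(C)C1
A1 | alternative 1 | cyclopenta-fused 3,4-dihydroisocoumarin (lactone C=O on C4, OCH2CH2 on C5, silyloxymethyl on C6 of the 2,2-dimethylindane) | O=C1OCCc2c(CO[Si](C)(C)C(C)(C)C)cc3c(c21)CC(C)(C)C3
A2 | alternative 1 | 5-[(tert-butyldimethylsilyl)oxy]pent-3-yn-1-yl 6,6-dimethyl-3-oxo-3,5,6,7-tetrahydrocyclopenta[c]pyran-1-carboxylate | O=C1C=C2CC(C)(C)CC2=C(O1)C(=O)OCCC#CCO[Si](C)(C)C(C)(C)C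
A3 | alternative 2 | methyl 6-{[(tert-butyldimethylsilyl)oxy]methyl}-5-(2-methoxy-2-oxoethyl)-2,2-dimethylindane-4-carboxylate | COC(=O)Cc1c(CO[Si](C)(C)C(C)(C)C)cc2c(c1C(=O)OC)CC(C)(C)C2
A4 | alternative 2 | tert-butyl[(7,7-dimethyldeca-2,4,9-triyn-1-yl)oxy]dimethylsilane | C#CCC(C)(C)CC#CC#CCO[Si](C)(C)C(C)(C)C
A5 | alternative 2 | 6-{[(tert-butyldimethylsilyl)oxy]methyl}-2,2-dimethyl-4,5-didehydroindane (aryne) | CC1(C)CC2=C(C1)C#CC(CO[Si](C)(C)C(C)(C)C)=C2
A6 | alternative 2 | dimethyl malonate | COC(=O)CC(=O)OC
A7 | alternative 3 | 4,6-bis{[(tert-butyldimethylsilyl)oxy]methyl}-5-ethenyl-2,2-dimethylindane | C=Cc1c(CO[Si](C)(C)C(C)(C)C)cc2c(c1CO[Si](C)(C)C(C)(C)C)CC(C)(C)C2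
A8 | alternative 3 | 7-ethenyl-6,8-bis({[tert-butyl(dimethyl)silyl]oxy}methyl)-2,2-dimethylspiro[3.5]nona-5,8-dien-7-ol | C=CC1(O)C(CO[Si](C)(C)C(C)(C)C)=CC2(CC(C)(C)C2)C=C1CO[Si](C)(C)C(C)(C)C
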